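**Plan**

Numbering used throughout: ring C1 (CH–O‑angelate), C2 (C=O), C3 (oxirane C–CH3), C4 (oxirane CH), C5 (CH2), C6 (CH); side chain C7(=C14H2)–C8H(OAc)–C9H2–C10H=C11(CH3)2.
Retrosynthesis: the ester bonds C8–OAc and C1–O‑angelate are cut first; then the ring bond C1–C6 together with the C7=C14 double bond (retro‑carbonyl‑ene), which opens the carbocycle to the acyclic epoxy keto aldehyde 20; then C1–C2, the C3–C4 oxirane, the C3=C4 and C6=C7 double bonds (two olefinations) and C9–C10.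
Feature that makes the event possible: the C1 carbinol next to the C2 ketone is the imprint of a 1,2‑dicarbonyl enophile, C6 carries the 1,1‑disubstituted C7=C14 vinyl group that an ene reaction leaves behind, and the cis‑oxirane C3–C4 holds C2 and C5 syn, so that the open chain folds into the six‑membered ring.
Forward: the chain is grown linearly from C8–C11 (C9–C10 bond), then C6=C7, then C3=C4; the oxirane is the first ring (step 8), C1 is added, the 1,2‑diol is oxidised to the glyoxal, the carbocycle is closed last (step 13), and the two esters are put on.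
Stereochemistry: C8 from methyl (S)‑glycidate; C3 and C4 from Katsuki–Sharpless epoxidation of the (Z)‑allylic alcohol 15 with D‑(−)‑tartrate; C1 and C6 in the key step (chair‑like ene array for the trans relation, chelating chiral copper catalyst matched with the oxirane for the face); both Z double bonds from Z‑selective olefinations; the angelate geometry from angelic acid.

Key step: step 13

Remark: centres that are formed without control and erased again (C2 in 18 and 19, the N,O‑acetal carbon of 10) are carried as mixtures, and their SMILES leave these centres undefined.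

**Route**

Step 1
Reactants: 1 methyl (2S)‑oxirane‑2‑carboxylate; 2 (2‑methylprop‑1‑en‑1‑yl)magnesium bromide
Product: 3 methyl (2S)‑2‑hydroxy‑5‑methylhex‑4‑enoate
Conditions: CuBr·SMe2 (10 mol %), THF, −40 °C
Reagents that add atoms: none
Why: Copper‑catalysed Grignard opening of a terminal epoxide, in which the alkenyl copper species attacks the unsubstituted oxirane carbon (SN2) faster than the ester at low temperature, so the C9–C10 bond is made and the C8 centre of 1 is carried over untouched.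

Step 2
Reactants: 3 methyl (2S)‑2‑hydroxy‑5‑methylhex‑4‑enoate
Product: 4 methyl (2S)‑2‑[(tert‑butyldimethylsilyl)oxy]‑5‑methylhex‑4‑enoate
Conditions: TBSCl, imidazole, DMF, rt
Reagents that add atoms: tert‑butyldimethylsilyl chloride, CC(C)(C)[Si](C)(C)Cl
Why: Standard silyl ether protection of the secondary alcohol, needed for the basic and oxidising steps that follow; no stereocentre is touched.

Step 3
Reactants: 4 methyl (2S)‑2‑[(tert‑butyldimethylsilyl)oxy]‑5‑methylhex‑4‑enoate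
Product: 6 (3S)‑3‑[(tert‑butyldimethylsilyl)oxy]‑6‑methylhept‑5‑en‑2‑one, via Weinreb amide 5 (not isolated)
Conditions: MeNH(OMe)·HCl, iPrMgCl, THF, −20 °C; then MeMgBr, −20 to 0 °C
Reagents that add atoms: methylmagnesium bromide, C[Mg]Br; N,O‑dimethylhydroxylamine hydrochloride, CNOC.Cl (its atoms stay only in 5)
Why: Weinreb ketone synthesis run in one pot, in which the magnesium amide converts the ester into amide 5 and the chelated tetrahedral adduct of 5 with MeMgBr stops at the ketone stage (C7 with its C14 methyl), without enolising the silyloxy‑bearing C8 at low temperature.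

Step 4
Reactants: 6 (3S)‑3‑[(tert‑butyldimethylsilyl)oxy]‑6‑methylhept‑5‑en‑2‑one; 7 [2‑(1,3‑dioxolan‑2‑yl)ethyl]triphenylphosphonium bromide
Product: 9 2‑[(2Z,4S)‑4‑[(tert‑butyldimethylsilyl)oxy]‑3,7‑dimethylocta‑2,6‑dien‑1‑yl]‑1,3‑dioxolane, via phosphorus ylide 8 (not isolated)
Conditions: 7, KN(SiMe3)2, THF, −78 to 0 °C; then 6, −78 °C to rt
Reagents that add atoms: none
Why: Wittig olefination of an α‑alkoxy methyl ketone with a non‑stabilised ylide under salt‑free conditions, a reaction type known to give the trisubstituted alkene with the ylide chain cis to the oxygen‑bearing carbon, here C5 cis to C8 (the Z geometry that the key step needs).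

Step 5
Reactants: 9 2‑[(2Z,4S)‑4‑[(tert‑butyldimethylsilyl)oxy]‑3,7‑dimethylocta‑2,6‑dien‑1‑yl]‑1,3‑dioxolane
Product: 11 (3Z,5S)‑5‑[(tert‑butyldimethylsilyl)oxy]‑4,8‑dimethylnona‑3,7‑dienal, via collidinium salt 10 (not isolated)
Conditions: Et3SiOTf, 2,4,6‑collidine, CH2Cl2, 0 °C; then H2O, rt
Reagents that add atoms: water, O; triethylsilyl trifluoromethanesulfonate, CC[Si](CC)(CC)OS(=O)(=O)C(F)(F)F, and 2,4,6‑trimethylpyridine, Cc1cc(C)nc(C)c1 (their atoms stay only in 10)
Why: Acetal cleavage by the silyl triflate/collidine method, which converts the dioxolane into the pyridinium N,O‑acetal 10 that water hydrolyses to the aldehyde, with no acid strong enough to move the C6=C7 double bond into conjugation or to cleave the silyl ether.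

Step 6
Reactants: 11 (3Z,5S)‑5‑[(tert‑butyldimethylsilyl)oxy]‑4,8‑dimethylnona‑3,7‑dienal; 12 ethyl 2‑[bis(2,2,2‑trifluoroethoxy)phosphoryl]propanoate
Product: 14 ethyl (2Z,5Z,7S)‑7‑[(tert‑butyldimethylsilyl)oxy]‑2,6,10‑trimethylundeca‑2,5,9‑trienoate, via potassium phosphonate 13 (not isolated)
Conditions: 12, KN(SiMe3)2, 18‑crown‑6, THF, −78 °C; then 11, −78 °C
Reagents that add atoms: none
Why: Still–Gennari variant of the Horner–Wadsworth–Emmons reaction, in which the electron‑poor phosphonate with a dissociated potassium ion eliminates fast from the kinetic adduct and gives the (Z)‑2‑methyl enoate (C2 cis to C5); addition at −78 °C should outrun deprotonation of the skipped aldehyde.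

Step 7
Reactants: 14 ethyl (2Z,5Z,7S)‑7‑[(tert‑butyldimethylsilyl)oxy]‑2,6,10‑trimethylundeca‑2,5,9‑trienoate
Product: 15 (2Z,5Z,7S)‑7‑[(tert‑butyldimethylsilyl)oxy]‑2,6,10‑trimethylundeca‑2,5,9‑trien‑1‑ol
Conditions: iBu2AlH, CH2Cl2, −78 °C
Reagents that add atoms: none
Why: 1,2‑Reduction of the enoate by the aluminium hydride gives the (Z)‑allylic alcohol without touching the isolated double bonds or the silyl ether.

Step 8
Reactants: 15 (2Z,5Z,7S)‑7‑[(tert‑butyldimethylsilyl)oxy]‑2,6,10‑trimethylundeca‑2,5,9‑trien‑1‑ol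
Product: 16 [(2R,3S)‑3‑[(2Z,4S)‑4‑[(tert‑butyldimethylsilyl)oxy]‑3,7‑dimethylocta‑2,6‑dien‑1‑yl]‑2‑methyloxiran‑2‑yl]methanol
Conditions: Ti(OiPr)4, diethyl D‑(−)‑tartrate, tBuOOH, 4 Å molecular sieves, CH2Cl2, −20 °C
Reagents that add atoms: tert‑butyl hydroperoxide, CC(C)(C)OO
Why: Katsuki–Sharpless asymmetric epoxidation, which oxidises only the allylic‑alcohol double bond and, with the D‑(−)‑tartrate, delivers oxygen to the face that gives C3 and C4 of the target; the cis relation of C2 and C5 follows from the Z olefin, and the enantiopure C8 centre turns any minor epoxide isomer into a separable diastereomer.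

Step 9
Reactants: 16 [(2R,3S)‑3‑[(2Z,4S)‑4‑[(tert‑butyldimethylsilyl)oxy]‑3,7‑dimethylocta‑2,6‑dien‑1‑yl]‑2‑methyloxiran‑2‑yl]methanol
Product: 17 (2S,3S)‑3‑[(2Z,4S)‑4‑[(tert‑butyldimethylsilyl)oxy]‑3,7‑dimethylocta‑2,6‑dien‑1‑yl]‑2‑methyloxirane‑2‑carbaldehyde
Conditions: Dess–Martin periodinane, NaHCO3, CH2Cl2, 0 °C to rt
Reagents that add atoms: none
Why: Buffered Dess–Martin oxidation of the primary alcohol gives the epoxy aldehyde, which cannot epimerise because C3 is quaternary.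

Step 10
Reactants: 17 (2S,3S)‑3‑[(2Z,4S)‑4‑[(tert‑butyldimethylsilyl)oxy]‑3,7‑dimethylocta‑2,6‑dien‑1‑yl]‑2‑methyloxirane‑2‑carbaldehyde
Product: 18 (1RS)‑1‑[(2R,3S)‑3‑[(2Z,4S)‑4‑[(tert‑butyldimethylsilyl)oxy]‑3,7‑dimethylocta‑2,6‑dien‑1‑yl]‑2‑methyloxiran‑2‑yl]‑2‑[dimethyl(propan‑2‑yloxy)silyl]ethan‑1‑ol (epimers at C2)
Conditions: (iPrO)Me2SiCH2MgCl, THF, −78 to 0 °C
Reagents that add atoms: {[dimethyl(propan‑2‑yloxy)silyl]methyl}magnesium chloride, CC(C)O[Si](C)(C)C[Mg]Cl (made beforehand from (chloromethyl)dimethyl(propan‑2‑yloxy)silane, CC(C)O[Si](C)(C)CCl, and Mg)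
Why: Grignard addition of a silylmethyl reagent that serves as a hydroxymethyl anion equivalent adds C1 to the aldehyde; the new carbinol centre C2 is formed without control, which is harmless because it becomes the ketone in step 12.

Step 11
Reactants: 18 the β‑hydroxy silane from step 10
Product: 19 (1RS)‑1‑[(2R,3S)‑3‑[(2Z,4S)‑4‑[(tert‑butyldimethylsilyl)oxy]‑3,7‑dimethylocta‑2,6‑dien‑1‑yl]‑2‑methyloxiran‑2‑yl]ethane‑1,2‑diol (epimers at C2)
Conditions: 30% H2O2, KF, KHCO3, THF/MeOH, rt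
Reagents that add atoms: hydrogen peroxide, OO
Why: Tamao–Fleming oxidation converts the C–Si bond of the alkoxysilane into C–OH under mildly basic conditions that should leave the oxirane, the isolated double bonds and the secondary silyl ether untouched.

Step 12
Reactants: 19 the epoxy 1,2‑diol from step 11
Product: 20 2‑[(2S,3S)‑3‑[(2Z,4S)‑4‑[(tert‑butyldimethylsilyl)oxy]‑3,7‑dimethylocta‑2,6‑dien‑1‑yl]‑2‑methyloxiran‑2‑yl]‑2‑oxoacetaldehyde
Conditions: (COCl)2, DMSO, CH2Cl2, −78 °C; then Et3N, −78 to −20 °C; non‑aqueous work‑up, used at once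
Reagents that add atoms: none
Why: Double Swern oxidation of the 1,2‑diol gives the 1,2‑dicarbonyl compound without C–C cleavage and erases the uncontrolled C2 centre; the glyoxal has no enolisable hydrogen because C3 is quaternary.

Step 13
Reactants: 20 2‑[(2S,3S)‑3‑[(2Z,4S)‑4‑[(tert‑butyldimethylsilyl)oxy]‑3,7‑dimethylocta‑2,6‑dien‑1‑yl]‑2‑methyloxiran‑2‑yl]‑2‑oxoacetaldehyde
Product: 21 (1S,3S,4S,6S)‑4‑[(3S)‑3‑[(tert‑butyldimethylsilyl)oxy]‑6‑methylhepta‑1,5‑dien‑2‑yl]‑3‑hydroxy‑1‑methyl‑7‑oxabicyclo[4.1.0]heptan‑2‑one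
Conditions: [Cu((S,S)‑tBu‑box)](SbF6)2 (10 mol %; tBu‑box = 2,2'‑(propane‑2,2‑diyl)bis[(4S)‑4‑tert‑butyl‑4,5‑dihydro‑1,3‑oxazole]), CH2Cl2 (0.01 M), 0 °C to rt
Reagents that add atoms: none
Why: Proposed new method: the copper bis(oxazoline) dication (divalent copper) should bind the 1,2‑dicarbonyl unit of 20 as a five‑membered chelate, and the activated formyl carbon C1 should then undergo a concerted but asynchronous carbonyl‑ene reaction with the C6=C7 double bond, in which C1 bonds to C6 while the formyl oxygen takes a hydrogen from the C14 methyl group, so that the C1 carbinol, the C7=C14 methylidene group and the carbocycle arise in one event. The closest known reaction types are the glyoxylate‑ene and arylglyoxal‑ene reactions between two molecules under catalysis by chelating chiral Lewis acids and the type 1 intramolecular carbonyl‑ene cyclisation of citronellal to isopulegol; what is new is an intramolecular ene reaction of a 2‑oxoaldehyde whose keto group ends up inside the ring. The six‑membered ring is closed by the C1–C6 bond in a type 1 ene closure (6‑exo‑trig at the formyl group, the ene double bond staying outside the ring) through a chair‑like array, made possible because the cis‑oxirane C3–C4 holds C2 and C5 syn as a Z double bond would. C6 is set relative to C1 by this array, in which the C1 oxygen (fixed in the chelate plane) and the C7 substituent are both pseudo‑equatorial and therefore trans; C1 is set by the face of the formyl group that is attacked, the Si face, which is the face left open by the (S,S)‑tert‑butyl ligand in glyoxylate‑ene reactions and also the face anti to the oxirane oxygen in the conformer that keeps the oxirane bisected by the C2 carbonyl plane, so that catalyst and substrate should reinforce each other. The step needs formyl‑over‑keto and six‑ over five‑ring selectivity (secured by the higher electrophilicity of the aldehyde and the quaternary C3 next to the ketone), hydrogen transfer from C14 and not from C8–H (secured by the Z geometry of C6=C7, which puts the methyl group trans to the tether where the formyl oxygen can reach it) and survival of the oxirane (secured by the mild chelated Lewis acid and the electron‑withdrawing acyl group on C3).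

Step 14
Reactants: 21 the α‑hydroxy ketone from step 13; 22 (2Z)‑2‑methylbut‑2‑enoic acid (angelic acid)
Product: 24 (1S,3S,4S,6S)‑4‑[(3S)‑3‑[(tert‑butyldimethylsilyl)oxy]‑6‑methylhepta‑1,5‑dien‑2‑yl]‑1‑methyl‑2‑oxo‑7‑oxabicyclo[4.1.0]heptan‑3‑yl (2Z)‑2‑methylbut‑2‑enoate, via mixed anhydride 23 (not isolated)
Conditions: 22, 2,4,6‑trichlorobenzoyl chloride, Et3N, toluene, rt; then 21, 70 °C
Reagents that add atoms: 2,4,6‑trichlorobenzoyl chloride, O=C(Cl)c1c(Cl)cc(Cl)cc1Cl (its atoms stay only in 23)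
Why: Yamaguchi‑type acylation with the preformed mixed anhydride and no nucleophilic catalyst, where the hindered aroyl carbonyl is not attacked and the addition–elimination that turns angelates into tiglates is avoided; the α‑ketol is the only free hydroxyl group and its trans‑diequatorial C1 configuration is the stable one.

Step 15
Reactants: 24 the angelate silyl ether from step 14
Product: 25 (1S,3S,4S,6S)‑4‑[(3S)‑3‑hydroxy‑6‑methylhepta‑1,5‑dien‑2‑yl]‑1‑methyl‑2‑oxo‑7‑oxabicyclo[4.1.0]heptan‑3‑yl (2Z)‑2‑methylbut‑2‑enoate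
Conditions: HF·pyridine, pyridine, THF, 0 °C to rt
Reagents that add atoms: none
Why: Fluoride cleavage of the secondary silyl ether with pyridine‑buffered HF·pyridine, conditions under which epoxides and enoate esters are known to survive.

Step 16
Reactants: 25 the C8 alcohol from step 15
Product: 26 (1S,3S,4S,6S)‑4‑[(3S)‑3‑(acetyloxy)‑6‑methylhepta‑1,5‑dien‑2‑yl]‑1‑methyl‑2‑oxo‑7‑oxabicyclo[4.1.0]heptan‑3‑yl (2Z)‑2‑methylbut‑2‑enoate (target, CNP0125636.1)
Conditions: Ac2O, pyridine, DMAP (cat.), CH2Cl2, 0 °C to rt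
Reagents that add atoms: acetic anhydride, CC(=O)OC(C)=O
Why: DMAP‑catalysed acetylation of the secondary allylic alcohol completes the target; no stereocentre is involved and the existing angelate is stable to these conditions.

**Compound list**

1 | methyl (2S)‑oxirane‑2‑carboxylate | COC(=O)[C@@H]1CO1 | starting material
2 | (2‑methylprop‑1‑en‑1‑yl)magnesium bromide | CC(C)=C[Mg]Br | starting material
3 | methyl (2S)‑2‑hydroxy‑5‑methylhex‑4‑enoate | COC(=O)[C@H](CC=C(C)C)O | intermediate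
4 | methyl (2S)‑2‑[(tert‑butyldimethylsilyl)oxy]‑5‑methylhex‑4‑enoate | COC(=O)[C@H](CC=C(C)C)O[Si](C)(C)C(C)(C)C | intermediate
5 | (2S)‑2‑[(tert‑butyldimethylsilyl)oxy]‑N‑methoxy‑N,5‑dimethylhex‑4‑enamide | CON(C)C(=O)[C@H](CC=C(C)C)O[Si](C)(C)C(C)(C)C | intermediate (not isolated)
6 | (3S)‑3‑[(tert‑butyldimethylsilyl)oxy]‑6‑methylhept‑5‑en‑2‑one | CC(=O)[C@H](CC=C(C)C)O[Si](C)(C)C(C)(C)C | intermediate
7 | [2‑(1,3‑dioxolan‑2‑yl)ethyl]triphenylphosphonium bromide | [Br-].O1CCOC1CC[P+](c2ccccc2)(c2ccccc2)c2ccccc2 | starting material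
8 | [2‑(1,3‑dioxolan‑2‑yl)ethylidene]triphenylphosphorane | O1CCOC1CC=P(c2ccccc2)(c2ccccc2)c2ccccc2 | intermediate (not isolated)
9 | 2‑[(2Z,4S)‑4‑[(tert‑butyldimethylsilyl)oxy]‑3,7‑dimethylocta‑2,6‑dien‑1‑yl]‑1,3‑dioxolane | O1CCOC1C/C=C(C)\[C@H](CC=C(C)C)O[Si](C)(C)C(C)(C)C | intermediate
10 | 1‑[(3Z,5S)‑5‑[(tert‑butyldimethylsilyl)oxy]‑4,8‑dimethyl‑1‑{2‑[(triethylsilyl)oxy]ethoxy}nona‑3,7‑dien‑1‑yl]‑2,4,6‑trimethylpyridin‑1‑ium trifluoromethanesulfonate | Cc1cc(C)[n+](c(C)c1)C(OCCO[Si](CC)(CC)CC)C/C=C(C)\[C@H](CC=C(C)C)O[Si](C)(C)C(C)(C)C.[O-]S(=O)(=O)C(F)(F)F | intermediate (not isolated)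
11 | (3Z,5S)‑5‑[(tert‑butyldimethylsilyl)oxy]‑4,8‑dimethylnona‑3,7‑dienal | O=CC/C=C(C)\[C@H](CC=C(C)C)O[Si](C)(C)C(C)(C)C | intermediate
12 | ethyl 2‑[bis(2,2,2‑trifluoroethoxy)phosphoryl]propanoate | CCOC(=O)C(C)P(=O)(OCC(F)(F)F)OCC(F)(F)F | starting material
13 | potassium salt of 12 (carbanion at C2) | [K+].CCOC(=O)[C-](C)P(=O)(OCC(F)(F)F)OCC(F)(F)F | intermediate (not isolated)
14 | ethyl (2Z,5Z,7S)‑7‑[(tert‑butyldimethylsilyl)oxy]‑2,6,10‑trimethylundeca‑2,5,9‑trienoate | CCOC(=O)/C(C)=C\C/C=C(C)\[C@H](CC=C(C)C)O[Si](C)(C)C(C)(C)C | intermediate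
15 | (2Z,5Z,7S)‑7‑[(tert‑butyldimethylsilyl)oxy]‑2,6,10‑trimethylundeca‑2,5,9‑trien‑1‑ol | OC/C(C)=C\C/C=C(C)\[C@H](CC=C(C)C)O[Si](C)(C)C(C)(C)C | intermediate
16 | [(2R,3S)‑3‑[(2Z,4S)‑4‑[(tert‑butyldimethylsilyl)oxy]‑3,7‑dimethylocta‑2,6‑dien‑1‑yl]‑2‑methyloxiran‑2‑yl]methanol | OC[C@@]1(C)O[C@H]1C/C=C(C)\[C@H](CC=C(C)C)O[Si](C)(C)C(C)(C)C | intermediate
17 | (2S,3S)‑3‑[(2Z,4S)‑4‑[(tert‑butyldimethylsilyl)oxy]‑3,7‑dimethylocta‑2,6‑dien‑1‑yl]‑2‑methyloxirane‑2‑carbaldehyde | O=C[C@@]1(C)O[C@H]1C/C=C(C)\[C@H](CC=C(C)C)O[Si](C)(C)C(C)(C)C | intermediate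
18 | (1RS)‑1‑[(2R,3S)‑3‑[(2Z,4S)‑4‑[(tert‑butyldimethylsilyl)oxy]‑3,7‑dimethylocta‑2,6‑dien‑1‑yl]‑2‑methyloxiran‑2‑yl]‑2‑[dimethyl(propan‑2‑yloxy)silyl]ethan‑1‑ol | CC(C)O[Si](C)(C)CC(O)[C@@]1(C)O[C@H]1C/C=C(C)\[C@H](CC=C(C)C)O[Si](C)(C)C(C)(C)C | intermediate
19 | (1RS)‑1‑[(2R,3S)‑3‑[(2Z,4S)‑4‑[(tert‑butyldimethylsilyl)oxy]‑3,7‑dimethylocta‑2,6‑dien‑1‑yl]‑2‑methyloxiran‑2‑yl]ethane‑1,2‑diol | OCC(O)[C@@]1(C)O[C@H]1C/C=C(C)\[C@H](CC=C(C)C)O[Si](C)(C)C(C)(C)C | intermediate
20 | 2‑[(2S,3S)‑3‑[(2Z,4S)‑4‑[(tert‑butyldimethylsilyl)oxy]‑3,7‑dimethylocta‑2,6‑dien‑1‑yl]‑2‑methyloxiran‑2‑yl]‑2‑oxoacetaldehyde | O=CC(=O)[C@@]1(C)O[C@H]1C/C=C(C)\[C@H](CC=C(C)C)O[Si](C)(C)C(C)(C)C | intermediate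
21 | (1S,3S,4S,6S)‑4‑[(3S)‑3‑[(tert‑butyldimethylsilyl)oxy]‑6‑methylhepta‑1,5‑dien‑2‑yl]‑3‑hydroxy‑1‑methyl‑7‑oxabicyclo[4.1.0]heptan‑2‑one | C=C([C@H](CC=C(C)C)O[Si](C)(C)C(C)(C)C)[C@@H]1C[C@@H]2O[C@]2(C)C(=O)[C@H]1O | intermediate
22 | (2Z)‑2‑methylbut‑2‑enoic acid (angelic acid) | C/C=C(/C)C(O)=O | starting material
23 | (2Z)‑2‑methylbut‑2‑enoic 2,4,6‑trichlorobenzoic anhydride | C/C=C(/C)C(=O)OC(=O)c1c(Cl)cc(Cl)cc1Cl | intermediate (not isolated)
24 | (1S,3S,4S,6S)‑4‑[(3S)‑3‑[(tert‑butyldimethylsilyl)oxy]‑6‑methylhepta‑1,5‑dien‑2‑yl]‑1‑methyl‑2‑oxo‑7‑oxabicyclo[4.1.0]heptan‑3‑yl (2Z)‑2‑methylbut‑2‑enoate | C=C([C@H](CC=C(C)C)O[Si](C)(C)C(C)(C)C)[C@@H]1C[C@@H]2O[C@]2(C)C(=O)[C@H]1OC(=O)/C(C)=C\C | intermediate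
25 | (1S,3S,4S,6S)‑4‑[(3S)‑3‑hydroxy‑6‑methylhepta‑1,5‑dien‑2‑yl]‑1‑methyl‑2‑oxo‑7‑oxabicyclo[4.1.0]heptan‑3‑yl (2Z)‑2‑methylbut‑2‑enoate | C=C([C@H](CC=C(C)C)O)[C@@H]1C[C@@H]2O[C@]2(C)C(=O)[C@H]1OC(=O)/C(C)=C\C | intermediate
26 | (1S,3S,4S,6S)‑4‑[(3S)‑3‑(acetyloxy)‑6‑methylhepta‑1,5‑dien‑2‑yl]‑1‑methyl‑2‑oxo‑7‑oxabicyclo[4.1.0]heptan‑3‑yl (2Z)‑2‑methylbut‑2‑enoate | C=C([C@H](CC=C(C)C)OC(C)=O)[C@@H]1C[C@@H]2O[C@]2(C)C(=O)[C@H]1OC(=O)/C(C)=C\C | target

**Step count and risks**

Total steps: 16. Longest linear sequence: 16 steps (1 to 26).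

Steps most likely to fail:

1. Step 13 (key step). What may go wrong: attack on the other face of the formyl group relative to the oxirane if ring strain and catalyst preferences do not match; a stepwise Prins pathway with loss of control over which hydrogen is transferred; Lewis‑acid opening of the oxirane; hydration or oligomerisation of the glyoxal before it cyclises. Fallback with known chemistry, setting out from diol 19: both hydroxyl groups are silylated (Et3SiOTf, 2,6‑lutidine) to give the bis(triethylsilyl) ether F1. Swern conditions then oxidise the primary triethylsilyl ether directly and selectively to the α‑silyloxy aldehyde F2. The established type 1 carbonyl‑ene cyclisation of an unactivated aldehyde (Me2AlCl, CH2Cl2, −78 °C, as for citronellal to isopulegol) closes the C1–C6 bond to the silyloxy cyclohexanol F3; the isomer with C1–OH trans to the C6 side chain and the side chain cis to the oxirane oxygen is separated, and epimers at C2 are carried on. F3 is acylated with mixed anhydride 23 as in step 14 to the angelate F4, the triethylsilyl ether is removed selectively (PPTS, MeOH, 0 °C) to give the ring alcohol F5, and Dess–Martin oxidation of F5 comes back to the route at 24.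

2. Step 5. What may go wrong: migration of the C6=C7 double bond into conjugation with the new aldehyde, loss of the secondary silyl ether, or self‑condensation of the skipped enal (which would also spoil step 6). Fallback setting out from ketone 6, which avoids any β,γ‑unsaturated aldehyde: the silyloxypropylidene ylide F6, made from {3‑[(tert‑butyldimethylsilyl)oxy]propyl}triphenylphosphonium bromide and KN(SiMe3)2, reacts with 6 in the same Z‑selective Wittig manner to give the bis‑silyl ether F7. Selective cleavage of the primary silyl ether (HF·pyridine, pyridine, THF, 0 °C) gives the homoallylic alcohol F8, iodination (I2, PPh3, imidazole) gives the iodide F9, and PPh3 (MeCN, 80 °C) gives the phosphonium iodide F10. Its ylide F11 (KN(SiMe3)2, THF, −78 °C) reacts with 1‑[(tert‑butyldimethylsilyl)oxy]propan‑2‑one in a second Z‑selective Wittig reaction of an α‑alkoxy ketone to give the bis‑silyl triene F12. Selective removal of the primary allylic silyl group (HF·pyridine, pyridine, THF, 0 °C) comes back to the route at 15, so steps 6 and 7 are also bypassed.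

3. Step 14. What may go wrong: isomerisation of the angelate to the tiglate during acyl transfer, epimerisation at C1 under the basic, warm conditions, or slow acylation of the hindered α‑ketol. Fallback setting out from 21, which builds the angelate double bond on the substrate instead of transferring it: esterification with 2‑(diphenoxyphosphoryl)propanoic acid (DCC, DMAP cat., CH2Cl2) gives the phosphonate ester F13, and a Z‑selective Horner–Wadsworth–Emmons reaction of this diaryl phosphonate with acetaldehyde (NaI, DBU, THF, −78 to 0 °C) comes back to the route at 24.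

**Further compounds**

F1 | step 13 | bis(triethylsilyl) ether of diol 19 (epimers at C2) | CC[Si](CC)(CC)OCC(O[Si](CC)(CC)CC)[C@@]1(C)O[C@H]1C/C=C(C)\[C@H](CC=C(C)C)O[Si](C)(C)C(C)(C)C
F2 | step 13 | 2‑[(triethylsilyl)oxy] aldehyde, 20 with C2 as CH–OSiEt3 (epimers at C2) | O=CC(O[Si](CC)(CC)CC)[C@@]1(C)O[C@H]1C/C=C(C)\[C@H](CC=C(C)C)O[Si](C)(C)C(C)(C)C
F3 | step 13 | silyloxy cyclohexanol, 21 with C2 as CH–OSiEt3 (epimers at C2) | C=C([C@H](CC=C(C)C)O[Si](C)(C)C(C)(C)C)[C@@H]1C[C@@H]2O[C@]2(C)C(O[Si](CC)(CC)CC)[C@H]1O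
F4 | step 13 | angelate of F3 | C=C([C@H](CC=C(C)C)O[Si](C)(C)C(C)(C)C)[C@@H]1C[C@@H]2O[C@]2(C)C(O[Si](CC)(CC)CC)[C@H]1OC(=O)/C(C)=C\C
F5 | step 13 | ring alcohol, 24 with C2 as CH–OH (epimers at C2) | C=C([C@H](CC=C(C)C)O[Si](C)(C)C(C)(C)C)[C@@H]1C[C@@H]2O[C@]2(C)C(O)[C@H]1OC(=O)/C(C)=C\C
F6 | step 5 | {3‑[(tert‑butyldimethylsilyl)oxy]propylidene}triphenylphosphorane | CC(C)(C)[Si](C)(C)OCCC=P(c1ccccc1)(c1ccccc1)c1ccccc1
F7 | step 5 | (3Z,5S)‑1,5‑bis[(tert‑butyldimethylsilyl)oxy]‑4,8‑dimethylnona‑3,7‑diene | CC(C)(C)[Si](C)(C)OCC/C=C(C)\[C@H](CC=C(C)C)O[Si](C)(C)C(C)(C)C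
F8 | step 5 | (3Z,5S)‑5‑[(tert‑butyldimethylsilyl)oxy]‑4,8‑dimethylnona‑3,7‑dien‑1‑ol | OCC/C=C(C)\[C@H](CC=C(C)C)O[Si](C)(C)C(C)(C)C
F9 | step 5 | (3Z,5S)‑5‑[(tert‑butyldimethylsilyl)oxy]‑1‑iodo‑4,8‑dimethylnona‑3,7‑diene | ICC/C=C(C)\[C@H](CC=C(C)C)O[Si](C)(C)C(C)(C)C
F10 | step 5 | [(3Z,5S)‑5‑[(tert‑butyldimethylsilyl)oxy]‑4,8‑dimethylnona‑3,7‑dien‑1‑yl]triphenylphosphonium iodide | [I-].c1ccc(cc1)[P+](c1ccccc1)(c1ccccc1)CC/C=C(C)\[C@H](CC=C(C)C)O[Si](C)(C)C(C)(C)C
F11 | step 5 | [(3Z,5S)‑5‑[(tert‑butyldimethylsilyl)oxy]‑4,8‑dimethylnona‑3,7‑dien‑1‑ylidene]triphenylphosphorane | c1ccc(cc1)P(c1ccccc1)(c1ccccc1)=CC/C=C(C)\[C@H](CC=C(C)C)O[Si](C)(C)C(C)(C)C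
F12 | step 5 | tert‑butyldimethylsilyl ether of 15 | CC(C)(C)[Si](C)(C)OC/C(C)=C\C/C=C(C)\[C@H](CC=C(C)C)O[Si](C)(C)C(C)(C)C
F13 | step 14 | 2‑(diphenoxyphosphoryl)propanoate ester of 21 | C=C([C@H](CC=C(C)C)O[Si](C)(C)C(C)(C)C)[C@@H]1C[C@@H]2O[C@]2(C)C(=O)[C@H]1OC(=O)C(C)P(=O)(Oc3ccccc3)Oc3ccccc3
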